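**Remark (assumption):** the target is achiral and has no stereocentre, so no step has to set configuration. Compounds 1, 5 and 7 are taken to be commercial.

## Analysis of the target

Target 15 is a flavonol: a 4H-chromen-4-one made of the benzo ring A (C4a, C5 to C8, C8a) and the pyranone ring C (O1, C2, C3, C4), with a 3,5-dihydroxy-4-methoxyphenyl ring B on C2. All difficulty is regiochemical and lies in telling oxygen functions apart. Ring A is pentasubstituted and carries four oxygens: the chelated C5–OH, C7–OH, C8–OMe and the ring oxygen O1 on C8a; only C6 bears hydrogen. The carbonyl-bearing carbon C4a is flanked by two oxygenated carbons, C5 and C8a, which differ only in their far neighbours (C6–H against C8–OMe). A ring C closure through a 2,6-dioxygenated aryl ketone can therefore go either way, and acid can equilibrate the 8-methoxy with the 6-methoxy series by ring opening (Wessely–Moser rearrangement). Two methyl ethers (on C8 and C4′), each flanked by oxygen functions, must survive while five hydroxyls are free at the end, which rules out Lewis-acid deprotection. The free polyphenol and the 3-hydroxypyranone are oxidizable, and ring C opens in strong base. The feature the route uses: on ring A, C5–OH is para to C8–OMe (a 4-methoxyphenol, a latent quinone monoketal), and the O1–C8a bond lies ortho to that methoxy group and meta to the C5 hydroxyl, which is the carbon where such a ketal accepts a nucleophile.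

## Retrosynthetic reasoning

**15 to 14.** The four benzyl–oxygen bonds (on O3, O7, O3′, O5′) are cut. One hydrogenolysis frees all hydroxyls and cannot touch the two methyl ethers, which a Lewis-acid deprotection could not guarantee.

**14 to 11 (through 13 and 12).** The O1–C8a bond is cut and C8a goes back to C–H, so the precursor is the open diketone 11, whose ring A is only a 4-methoxyphenol. The textbook cut at O1–C2 leaves a ketone with two competing ortho oxygens. The cut at O1–C8a leaves a ketone with one ortho oxygen, the future C5–OH, and that oxygen is a dienone carbonyl at the moment of ring closure. The forward reaction has to oxidize the phenol to the dimethyl ketal 12, add the side-chain enol oxygen to C8a (13), and expel one methoxy group with rearomatization. What is gained: the regiochemistry of ring A follows from where a quinone monoketal accepts nucleophiles, the ring A precursor needs three oxygens instead of four, and the C8 methoxy group is present from the start.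

**11 to 10 to 6 and 9.** The C2–C3 bond is cut. It is formed by Baker–Venkataraman acyl transfer inside ester 10, made from ketone 6 and acid 9. The C5 oxygen serves as the relay for the acyl group; this is harmless because it is not the ring oxygen. The C3 oxygen comes in as a benzyl ether on the ketone carbon of 6, so no separate oxidation at C3 is needed.

**6 to 4 and 5.** The C4–C4a bond is cut between aryl bromide 4 and Weinreb amide 5. The bromine marks the carbon para to the benzyloxy group, so no Friedel–Crafts chemistry and no Lewis acid near the benzyl ether is needed.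

**4 to 2 to 1.** The C5–O bond is cut: this oxygen comes from the formyl group of 2 by Baeyer–Villiger oxidation, and 2 is the benzyl ether of commercial 1. In 1 the bromine, the methoxy group and the free hydroxyl already sit where C4a, C8–OMe and C7–O are needed.

**9 to 7.** The benzyl–oxygen bonds of ring B are cut: exhaustive benzylation of 7 and hydrolysis of the benzyl ester 8.

## Alternatives that were turned down

**Alternative 1:** the textbook cut at O1–C2 with oxidation at C3 (Algar–Flynn–Oyamada reaction).
- Forward key step: chalcone A2, from ketone A1 and a ring B aldehyde, would be treated with alkaline H2O2, which closes ring C through the hydroxyl next to the methoxy group and oxidizes C3 to give A3; hydrogenolysis would finish.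
- Why turned down: all the difficulty moves into A1. Its acetyl group sits between two oxygens that both chelate the carbonyl and differ only in a substituent two atoms away, so partial benzylation of the parent triol has no handle to leave the right one free. Oxygenation of a simpler 2-hydroxy-4,6-dialkoxy ketone goes para to the free hydroxyl and leads into the 6-methoxy series. A1 would need its own protecting-group-heavy synthesis of about five steps. In addition, a chalcone with a substituent at C6′ such as A2 is twisted out of conjugation; this is the case in which the epoxide intermediate tends to open at the alpha carbon and give an aurone.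

**Alternative 2:** a late cut of the C8–O bond (Elbs persulfate oxidation).
- Forward key step: A4, which has no substituent on C8 and comes from a phloroglucinol-type ketone with equivalent ortho oxygens, would be hydroxylated para to the C5 hydroxyl with K2S2O8 in aqueous alkali to give A5. Methylation of the unchelated C8 hydroxyl would then give 14.
- Why turned down: it uses the same para relation as the chosen route, but the key step forms one C–O bond and none of the skeleton. It needs the C5 phenoxide in aqueous base, where the chelated hydroxyl is only partly ionized and hydroxide can open ring C. The electrophilic peroxydisulfate can also attack C6 and the electron-rich C2=C3 bond. Two further steps follow the oxidation, and the weakest step sits at the end of the sequence.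

**Alternative 3:** a late cut of the C5–O bond (ketone-directed C–H hydroxylation).
- Forward key step: ring C would be built the textbook way from a ring A ketone with a single ortho hydroxyl. The tetraacetate A6 would be cyclometalated at C5 through the C4 carbonyl with [Ru(p-cymene)Cl2]2 and oxidized with PhI(OCOCF3)2 in CF3CO2H/(CF3CO)2O to give A7; deacetylation would give 15.
- Why turned down: the medium is strongly acidic and oxidizing. Benzyl ethers would not survive, so all hydroxyls must be carried as esters, which adds a protecting-group exchange. The trioxygenated ring B stays the most electron-rich arene and competes for the trivalent iodine oxidant. The C4 carbonyl is a vinylogous ester flanked by an acyloxy group and is a weak directing group. The skeleton synthesis remains the textbook one, and the riskiest step again falls on the most advanced intermediate.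

Key step: step 7

## Route

**Step 1**
Reactants: 1 2-bromo-5-hydroxy-4-methoxybenzaldehyde
Product: 2 5-(benzyloxy)-2-bromo-4-methoxybenzaldehyde
Conditions: BnBr (1.2 equiv), K2CO3 (1.5 equiv), DMF, 23 °C
Reagents that add atoms: benzyl bromide, BrCc1ccccc1
Why: Williamson ether synthesis on the only acidic hydroxyl; the aldehyde and the aryl bromide are inert to K2CO3 in DMF.

**Step 2**
Reactants: 2 5-(benzyloxy)-2-bromo-4-methoxybenzaldehyde
Product: 4 5-(benzyloxy)-2-bromo-4-methoxyphenol, via aryl formate 3 (not isolated)
Conditions: mCPBA (1.3 equiv), CH2Cl2, 0 to 23 °C; then K2CO3 (0.1 equiv), MeOH, 23 °C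
Reagents that add atoms: 3-chloroperbenzoic acid, OOC(=O)c1cccc(Cl)c1
Why: Baeyer–Villiger oxidation of an electron-rich benzaldehyde, in which the aryl group with a para methoxy group migrates in preference to hydride; mild methanolysis of formate 3 frees the phenol that becomes the C5 hydroxyl. The bromide and the benzyl ether are not affected.

**Step 3**
Reactants: 4 5-(benzyloxy)-2-bromo-4-methoxyphenol; 5 2-(benzyloxy)-N-methoxy-N-methylacetamide
Product: 6 2-(benzyloxy)-1-[4-(benzyloxy)-2-hydroxy-5-methoxyphenyl]ethan-1-one
Conditions: n-BuLi (2.2 equiv), THF, −78 °C; then 5, −78 to 0 °C; aq. NH4Cl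
Reagents that add atoms: none
Why: the first equivalent of n-BuLi deprotonates the phenol and the second effects bromine–lithium exchange; the ortho-lithiophenoxide adds to the Weinreb amide to give a chelated tetrahedral intermediate that stops at the ketone (Weinreb ketone synthesis). The acyl group is thereby fixed at the future C4a while C8a remains C–H.

**Step 4**
Reactants: 7 3,5-dihydroxy-4-methoxybenzoic acid
Product: 9 3,5-bis(benzyloxy)-4-methoxybenzoic acid, via benzyl ester 8 (not isolated)
Conditions: BnBr (3.5 equiv), K2CO3 (4 equiv), DMF, 60 °C; then aq. NaOH, MeOH, 70 °C; HCl to pH 2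
Reagents that add atoms: benzyl bromide, BrCc1ccccc1
Why: exhaustive O-benzylation of both phenols and the acid, then saponification of the benzyl ester in the same flask; aryl benzyl ethers are stable to hydroxide.

**Step 5**
Reactants: 6 2-(benzyloxy)-1-[4-(benzyloxy)-2-hydroxy-5-methoxyphenyl]ethan-1-one; 9 3,5-bis(benzyloxy)-4-methoxybenzoic acid
Product: 10 5-(benzyloxy)-2-[2-(benzyloxy)acetyl]-4-methoxyphenyl 3,5-bis(benzyloxy)-4-methoxybenzoate
Conditions: EDC·HCl (1.5 equiv), DMAP (0.2 equiv), CH2Cl2, 23 °C
Reagents that add atoms: none
Why: Steglich esterification; DMAP transfers the activated aroyl group to the chelated phenol and places it for the intramolecular acyl transfer of step 6.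

**Step 6**
Reactants: 10 5-(benzyloxy)-2-[2-(benzyloxy)acetyl]-4-methoxyphenyl 3,5-bis(benzyloxy)-4-methoxybenzoate
Product: 11 racemic 2-(benzyloxy)-1-[4-(benzyloxy)-2-hydroxy-5-methoxyphenyl]-3-[3,5-bis(benzyloxy)-4-methoxyphenyl]propane-1,3-dione
Conditions: LiN(SiMe3)2 (2.5 equiv), THF, −78 to 0 °C; AcOH quench at −20 °C
Reagents that add atoms: none
Why: Baker–Venkataraman rearrangement: the ketone enolate attacks the neighbouring aryl ester through a six-membered transition state, forming the C2–C3 bond and releasing the phenoxide needed for step 7. The carbon between the carbonyl groups is racemic and labile and becomes sp2 later; the cold acetic acid quench avoids acid-driven closure through the C5 hydroxyl.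

**Step 7**
Reactants: 11 racemic 2-(benzyloxy)-1-[4-(benzyloxy)-2-hydroxy-5-methoxyphenyl]-3-[3,5-bis(benzyloxy)-4-methoxyphenyl]propane-1,3-dione
Product: 14 3,7-bis(benzyloxy)-2-[3,5-bis(benzyloxy)-4-methoxyphenyl]-5-hydroxy-8-methoxy-4H-chromen-4-one, via quinone monoketal 12 (not isolated), via dihydrochromenone 13 (not isolated)
Conditions: PhI(OAc)2 (1.05 equiv), MeOH–CH2Cl2, −20 to 0 °C; evaporation, then toluene, Et3N (0.2 equiv), 23 °C; then camphorsulfonic acid (0.3 equiv), 40 °C
Reagents that add atoms: methanol, CO
Why: Proposed new method: PhI(OAc)2 in methanol should convert the 4-methoxyphenol unit of 11 (C5–OH para to C8–OMe) into the 4,4-dimethoxycyclohexa-2,5-dienone 12, the usual fate of 4-methoxyphenols with this trivalent iodine reagent, and in 12 the C5 oxygen is a ketone and can no longer close ring C in the textbook direction. C8a of 12 is the beta carbon of an alkylidene-1,3-dicarbonyl unit (conjugated to both C5=O and C4=O) next to the ketal carbon, whereas the other beta carbon, C7, carries the benzyloxy group and is a deactivated vinylogous ester carbon, so the enol oxygen on C2 should add to C8a only. This closes ring C in the 6-endo-trig mode (oxa-Michael addition; the same bond results from an oxa-6π electrocyclization of the C4 enol tautomer, a 1-oxatriene) and gives 13, while attack by the central carbon would need a four-membered ring and is excluded. Acid then ionizes the C8 ketal to a cation stabilized by the oxygens on C7 and C5, and loss of the C8a proton expels methanol and restores ring A, which makes the sequence irreversible; the C8 methoxy group of 14 may stem from either methoxy group of the ketal. The closest known reaction types are the conjugate addition of heteroatom and carbon nucleophiles to quinone monoketals followed by aromatization with loss of methanol, which places the nucleophile ortho to the remaining methoxy group and meta to the phenol, and the addition of alcohols to C3 of 2-acyl-1,4-benzoquinones; closing a chromone ring with a diketone enol in this way is the new element. No stereocentre is set: C8a of 13 forms as a racemate and becomes sp2 in 14, and the labile carbon between the carbonyl groups of 11 becomes C3. The step needs oxidation of the phenol in preference to the diketone (secured by the single free phenol and by the benzyloxy group on the central carbon, which blocks iodonium ylide formation) and oxygen attack by the enol in preference to methanol (secured by removing methanol before base and acid are added, and by the slight excess of oxidant only, so that the 5-hydroxy-8-methoxy product is not oxidized again).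

**Step 8**
Reactants: 14 3,7-bis(benzyloxy)-2-[3,5-bis(benzyloxy)-4-methoxyphenyl]-5-hydroxy-8-methoxy-4H-chromen-4-one
Product: 15 3,5,7-trihydroxy-2-(3,5-dihydroxy-4-methoxyphenyl)-8-methoxy-4H-chromen-4-one
Conditions: H2 (1 atm), Pd/C (10% palladium on carbon), THF–MeOH, 23 °C
Reagents that add atoms: none
Why: hydrogenolysis of the four benzyl ethers; the methyl ethers, the chelated C5 hydroxyl and the C2=C3 bond of the flavonol should not be affected at 1 atm and room temperature.

## Compound list

1 | 2-bromo-5-hydroxy-4-methoxybenzaldehyde | COc1cc(Br)c(C=O)cc1O | starting material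
2 | 5-(benzyloxy)-2-bromo-4-methoxybenzaldehyde | COc1cc(Br)c(C=O)cc1OCc1ccccc1 | intermediate
3 | 5-(benzyloxy)-2-bromo-4-methoxyphenyl formate | COc1cc(Br)c(OC=O)cc1OCc1ccccc1 | intermediate
4 | 5-(benzyloxy)-2-bromo-4-methoxyphenol | COc1cc(Br)c(O)cc1OCc1ccccc1 | intermediate
5 | 2-(benzyloxy)-N-methoxy-N-methylacetamide | CON(C)C(=O)COCc1ccccc1 | starting material
6 | 2-(benzyloxy)-1-[4-(benzyloxy)-2-hydroxy-5-methoxyphenyl]ethan-1-one | COc1cc(C(=O)COCc2ccccc2)c(O)cc1OCc1ccccc1 | intermediate
7 | 3,5-dihydroxy-4-methoxybenzoic acid | COc1c(O)cc(C(=O)O)cc1O | starting material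
8 | benzyl 3,5-bis(benzyloxy)-4-methoxybenzoate | COc1c(OCc2ccccc2)cc(C(=O)OCc2ccccc2)cc1OCc1ccccc1 | intermediate
9 | 3,5-bis(benzyloxy)-4-methoxybenzoic acid | COc1c(OCc2ccccc2)cc(C(=O)O)cc1OCc1ccccc1 | intermediate
10 | 5-(benzyloxy)-2-[2-(benzyloxy)acetyl]-4-methoxyphenyl 3,5-bis(benzyloxy)-4-methoxybenzoate | COc1cc(C(=O)COCc2ccccc2)c(OC(=O)c2cc(OCc3ccccc3)c(OC)c(OCc3ccccc3)c2)cc1OCc1ccccc1 | intermediate
11 | racemic 2-(benzyloxy)-1-[4-(benzyloxy)-2-hydroxy-5-methoxyphenyl]-3-[3,5-bis(benzyloxy)-4-methoxyphenyl]propane-1,3-dione (keto form; labile centre) | COc1cc(C(=O)C(OCc2ccccc2)C(=O)c2cc(OCc3ccccc3)c(OC)c(OCc3ccccc3)c2)c(O)cc1OCc1ccccc1 | intermediate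
12 | racemic 2-(benzyloxy)-1-[4-(benzyloxy)-3,3-dimethoxy-6-oxocyclohexa-1,4-dien-1-yl]-3-[3,5-bis(benzyloxy)-4-methoxyphenyl]propane-1,3-dione | COC1(OC)C=C(C(=O)C(OCc2ccccc2)C(=O)c2cc(OCc3ccccc3)c(OC)c(OCc3ccccc3)c2)C(=O)C=C1OCc1ccccc1 | intermediate
13 | racemic 3,7-bis(benzyloxy)-2-[3,5-bis(benzyloxy)-4-methoxyphenyl]-5-hydroxy-8,8-dimethoxy-8,8a-dihydro-4H-chromen-4-one | COC1(OC)C2OC(c3cc(OCc4ccccc4)c(OC)c(OCc4ccccc4)c3)=C(OCc3ccccc3)C(=O)C2=C(O)C=C1OCc1ccccc1 | intermediate
14 | 3,7-bis(benzyloxy)-2-[3,5-bis(benzyloxy)-4-methoxyphenyl]-5-hydroxy-8-methoxy-4H-chromen-4-one | COc1c(OCc2ccccc2)cc(O)c2c(=O)c(OCc3ccccc3)c(-c3cc(OCc4ccccc4)c(OC)c(OCc4ccccc4)c3)oc12 | intermediate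
15 | 3,5,7-trihydroxy-2-(3,5-dihydroxy-4-methoxyphenyl)-8-methoxy-4H-chromen-4-one | COc1c(O)cc(-c2oc3c(OC)c(O)cc(O)c3c(=O)c2O)cc1O | target

## Step count and least certain steps

Total step count: 8. Longest linear sequence: 7 steps (steps 1, 2, 3, 5, 6, 7, 8, from 1 to 15); the ring B branch is one step (step 4).

**Step 7 (key step, proposed new method).** The oxidant may attack the diketone enol instead of the chelated, acyl-deactivated phenol. Methanol may add to C8a of the dienone faster than the enol oxygen and aromatize irreversibly. Traces of water may hydrolyse the ketal to the quinone, with loss of the C8 methyl group.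
Fallback with known reactions, in which the same oxygen is brought in stepwise and intermolecularly before ring B is attached. It sets out from ketone 6 and comes back to the route at 15.
- PhI(OAc)2 in MeOH should give the isolable quinone monoketal 2-(benzyloxy)-1-[4-(benzyloxy)-3,3-dimethoxy-6-oxocyclohexa-1,4-dien-1-yl]ethan-1-one F1.
- Base-catalysed conjugate addition of allyl alcohol (K2CO3, 0 °C) to its doubly activated double bond, then acid-induced loss of methanol (camphorsulfonic acid, CH2Cl2), should give 1-[2-(allyloxy)-4-(benzyloxy)-6-hydroxy-3-methoxyphenyl]-2-(benzyloxy)ethan-1-one F2. This is the known conversion of quinone monoketals into 3-substituted 4-methoxyphenols.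
- Benzylation of the chelated phenol (BnBr, K2CO3, DMF, 60 °C) gives 1-[2-(allyloxy)-4,6-bis(benzyloxy)-3-methoxyphenyl]-2-(benzyloxy)ethan-1-one F3.
- Removal of the allyl group with Pd(PPh3)4 and morpholine gives 2-(benzyloxy)-1-[4,6-bis(benzyloxy)-2-hydroxy-3-methoxyphenyl]ethan-1-one F4, in which only the oxygen next to the methoxy group is free.
- Esterification with acid 9 under the conditions of step 5 gives 3,5-bis(benzyloxy)-2-[2-(benzyloxy)acetyl]-6-methoxyphenyl 3,5-bis(benzyloxy)-4-methoxybenzoate F5.
- Baker–Venkataraman transfer under the conditions of step 6 gives racemic 2-(benzyloxy)-1-[4,6-bis(benzyloxy)-2-hydroxy-3-methoxyphenyl]-3-[3,5-bis(benzyloxy)-4-methoxyphenyl]propane-1,3-dione F6.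
- Ordinary cyclodehydration (TsOH, toluene, 80 °C) gives 3,5,7-tris(benzyloxy)-2-[3,5-bis(benzyloxy)-4-methoxyphenyl]-8-methoxy-4H-chromen-4-one F7.
- Hydrogenolysis of F7 under the conditions of step 8 gives 15.

**Step 3.** Proton transfer from the alpha-methylene group of amide 5 to the aryllithium (reduction of the C–Br bond to C–H) or sluggish addition of the phenoxide-bearing aryllithium may cut conversion.
Fallback, which sets out from 4 and comes back at 6:
- Protection as the methoxymethyl ether (MOMCl, iPr2NEt) gives 1-(benzyloxy)-4-bromo-2-methoxy-5-(methoxymethoxy)benzene F8.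
- Bromine–lithium exchange with one equivalent of n-BuLi and addition to (benzyloxy)acetaldehyde gives racemic 2-(benzyloxy)-1-[4-(benzyloxy)-5-methoxy-2-(methoxymethoxy)phenyl]ethan-1-ol F9.
- Oxidation with Dess–Martin periodinane gives 2-(benzyloxy)-1-[4-(benzyloxy)-5-methoxy-2-(methoxymethoxy)phenyl]ethan-1-one F10.
- HCl in MeOH removes the acetal and gives 6.

**Step 6.** The enolate carries a benzyloxy group and is hindered, so the intramolecular acyl transfer may be slow and cleavage of the aryl ester may compete. On contact with acid the product may cyclodehydrate through the C5 hydroxyl in the textbook direction.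
Fallback, which sets out from 6 and 9 and comes back at 11: acid 9 is converted with (COCl)2 and catalytic DMF into 3,5-bis(benzyloxy)-4-methoxybenzoyl chloride F11. Ketone 6 is converted with LiN(SiMe3)2 (3 equiv, THF, −78 °C) into its phenoxide–enolate dianion, which is C-acylated directly by F11 to give 11 after a cold acetic acid quench.

**Step 8.** Cleavage of the hindered benzyl ether on O3 may be incomplete, the C2=C3 bond may be over-reduced on long exposure, and the chelating polyphenol product may poison the catalyst.
Fallback, which sets out from 14 and ends at 15: Lewis-acid debenzylation with BCl3 and pentamethylbenzene as cation scavenger in CH2Cl2 at −78 °C, conditions under which aryl methyl ethers are retained (no new compound, F0).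

## Further compounds

F1 | step 7 | 2-(benzyloxy)-1-[4-(benzyloxy)-3,3-dimethoxy-6-oxocyclohexa-1,4-dien-1-yl]ethan-1-one | COC1(OC)C=C(C(=O)COCc2ccccc2)C(=O)C=C1OCc1ccccc1
F2 | step 7 | 1-[2-(allyloxy)-4-(benzyloxy)-6-hydroxy-3-methoxyphenyl]-2-(benzyloxy)ethan-1-one | COc1c(OCc2ccccc2)cc(O)c(C(=O)COCc2ccccc2)c1OCC=C
F3 | step 7 | 1-[2-(allyloxy)-4,6-bis(benzyloxy)-3-methoxyphenyl]-2-(benzyloxy)ethan-1-one | COc1c(OCc2ccccc2)cc(OCc2ccccc2)c(C(=O)COCc2ccccc2)c1OCC=C
F4 | step 7 | 2-(benzyloxy)-1-[4,6-bis(benzyloxy)-2-hydroxy-3-methoxyphenyl]ethan-1-one | COc1c(OCc2ccccc2)cc(OCc2ccccc2)c(C(=O)COCc2ccccc2)c1O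
F5 | step 7 | 3,5-bis(benzyloxy)-2-[2-(benzyloxy)acetyl]-6-methoxyphenyl 3,5-bis(benzyloxy)-4-methoxybenzoate | COc1c(OCc2ccccc2)cc(OCc2ccccc2)c(C(=O)COCc2ccccc2)c1OC(=O)c1cc(OCc2ccccc2)c(OC)c(OCc2ccccc2)c1
F6 | step 7 | racemic 2-(benzyloxy)-1-[4,6-bis(benzyloxy)-2-hydroxy-3-methoxyphenyl]-3-[3,5-bis(benzyloxy)-4-methoxyphenyl]propane-1,3-dione | COc1c(OCc2ccccc2)cc(OCc2ccccc2)c(C(=O)C(OCc2ccccc2)C(=O)c2cc(OCc3ccccc3)c(OC)c(OCc3ccccc3)c2)c1O
F7 | step 7 | 3,5,7-tris(benzyloxy)-2-[3,5-bis(benzyloxy)-4-methoxyphenyl]-8-methoxy-4H-chromen-4-one | COc1c(OCc2ccccc2)cc(OCc2ccccc2)c2c(=O)c(OCc3ccccc3)c(-c3cc(OCc4ccccc4)c(OC)c(OCc4ccccc4)c3)oc12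
F8 | step 3 | 1-(benzyloxy)-4-bromo-2-methoxy-5-(methoxymethoxy)benzene | COCOc1cc(OCc2ccccc2)c(OC)cc1Br
F9 | step 3 | racemic 2-(benzyloxy)-1-[4-(benzyloxy)-5-methoxy-2-(methoxymethoxy)phenyl]ethan-1-ol | COCOc1cc(OCc2ccccc2)c(OC)cc1C(O)COCc1ccccc1
F10 | step 3 | 2-(benzyloxy)-1-[4-(benzyloxy)-5-methoxy-2-(methoxymethoxy)phenyl]ethan-1-one | COCOc1cc(OCc2ccccc2)c(OC)cc1C(=O)COCc1ccccc1
F11 | step 6 | 3,5-bis(benzyloxy)-4-methoxybenzoyl chloride | COc1c(OCc2ccccc2)cc(C(Cl)=O)cc1OCc1ccccc1
F0 | step 8 | none | none
A1 | alternative 1 | 1-[4,6-bis(benzyloxy)-2-hydroxy-3-methoxyphenyl]ethan-1-one | COc1c(O)c(C(C)=O)c(OCc2ccccc2)cc1OCc1ccccc1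
A2 | alternative 1 | (E)-1-[4,6-bis(benzyloxy)-2-hydroxy-3-methoxyphenyl]-3-[3,5-bis(benzyloxy)-4-methoxyphenyl]prop-2-en-1-one | COc1c(O)c(C(=O)/C=C/c2cc(OCc3ccccc3)c(OC)c(OCc3ccccc3)c2)c(OCc2ccccc2)cc1OCc1ccccc1
A3 | alternative 1 | 5,7-bis(benzyloxy)-2-[3,5-bis(benzyloxy)-4-methoxyphenyl]-3-hydroxy-8-methoxy-4H-chromen-4-one | COc1c(OCc2ccccc2)cc(OCc2ccccc2)c2c(=O)c(O)c(-c3cc(OCc4ccccc4)c(OC)c(OCc4ccccc4)c3)oc12
A4 | alternative 2 | 3,7-bis(benzyloxy)-2-[3,5-bis(benzyloxy)-4-methoxyphenyl]-5-hydroxy-4H-chromen-4-one | O=c1c(OCc2ccccc2)c(-c2cc(OCc3ccccc3)c(OC)c(OCc3ccccc3)c2)oc2cc(OCc3ccccc3)cc(O)c12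
A5 | alternative 2 | 3,7-bis(benzyloxy)-2-[3,5-bis(benzyloxy)-4-methoxyphenyl]-5,8-dihydroxy-4H-chromen-4-one | O=c1c(OCc2ccccc2)c(-c2cc(OCc3ccccc3)c(OC)c(OCc3ccccc3)c2)oc2c(O)c(OCc3ccccc3)cc(O)c12
A6 | alternative 3 | 2-[3,5-bis(acetyloxy)-4-methoxyphenyl]-8-methoxy-4-oxo-4H-chromene-3,7-diyl diacetate | COc1c(OC(C)=O)ccc2c(=O)c(OC(C)=O)c(-c3cc(OC(C)=O)c(OC)c(OC(C)=O)c3)oc12
A7 | alternative 3 | 2-[3,5-bis(acetyloxy)-4-methoxyphenyl]-5-hydroxy-8-methoxy-4-oxo-4H-chromene-3,7-diyl diacetate | COc1c(OC(C)=O)cc(O)c2c(=O)c(OC(C)=O)c(-c3cc(OC(C)=O)c(OC)c(OC(C)=O)c3)oc12
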